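## Retrosynthetic overview
1. Target 5 ⇒ remove the O‑acetyl group and disconnect the C15–O bond. A 1,3‑oxygen shift (C15 → C13) leads back to (−)‑sclareol 1.
2. C5, C8, C9, C10 and the free 8α‑OH are bought with 1. C13 stops being a stereocentre, and the only new stereo element is the E C13=C14 bond.
3. No ring is formed. Rings A and B (the trans‑decalin) come intact from 1.
4. Forward: one pot, with reversible oxygen transposition on vanadium and a lipase that removes only the E primary alcohol as its acetate.

Assumption: commercial (−)‑sclareol from clary sage is the single enantiomer (5S,8R,9R,10S,13R). Its four ring stereocentres are those written in the target SMILES.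

## Route

Step 1
Reactants: 1 (−)‑sclareol, (13R)‑labd‑14‑ene‑8α,13‑diol
Product: 5 (13E)‑8α‑hydroxylabd‑13‑en‑15‑yl acetate, via 13‑episclareol 2 (not isolated), via Z‑diol 3 (not isolated), via E‑diol 4 (not isolated)
Conditions: VO(OSiPh3)3 (10 mol%), an immobilised lipase (chosen from a panel to give the E acetate), isopropenyl acetate (1.5 equiv, added over 24 h), toluene, argon, 70 °C, 48 h; filter, SiO2
Reagents that add atoms: isopropenyl acetate, CC(=C)OC(C)=O
Why: Proposed new method: geometry‑convergent dynamic kinetic acetylation, in which VO(OSiPh3)3 (pentavalent vanadium) exchanges one silanolate for the less hindered C13 alkoxide of 1 and relays oxygen from C13 to C15 through a closed six‑membered chair [3,3] shift (V=O bonds to C15 while C13–O breaks), making the key C15–O bond without a free allyl cation that the C8 hydroxyl could trap; the shift is reversible and keeps 1, 2, 3 and 4 in equilibrium, the lipase acetylates only primary hydroxyls (both tertiary hydroxyls are inert), and one with a narrow funnel should accept the rod‑shaped E‑diol 4 much faster than the bent Z‑diol 3, whose decalin folds back over the carbinol; acetates do not bind vanadium, so 5 is a kinetic sink and the E geometry is set under Curtin–Hammett control (slow addition of the acyl donor keeps acylation slower than equilibration) while C5, C8, C9 and C10 are untouched; closest known reaction type: lipase/oxovanadium dynamic kinetic resolution of racemic allylic alcohols with 1,3‑transposition, so far used to select a carbinol stereocentre and not the geometry of a trisubstituted alkene made from a tertiary vinyl carbinol.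

Mass balance: C20H36O2 (1) + C5H8O2 → C22H38O3 (5) + C3H6O.

## Compound list
1 | (−)‑sclareol, (13R)‑labd‑14‑ene‑8α,13‑diol; trans‑decalin with equatorial 8α‑OH, axial 8β‑CH3 and β side chain at C9 | C=C[C@](C)(O)CC[C@@H]1[C@@]2(C)CCCC(C)(C)[C@@H]2CC[C@@]1(C)O | starting material
2 | 13‑episclareol, (13S)‑labd‑14‑ene‑8α,13‑diol | C=C[C@@](C)(O)CC[C@@H]1[C@@]2(C)CCCC(C)(C)[C@@H]2CC[C@@]1(C)O | intermediate (not isolated)
3 | (13Z)‑labd‑13‑ene‑8α,15‑diol | OC/C=C(/C)CC[C@@H]1[C@@]2(C)CCCC(C)(C)[C@@H]2CC[C@@]1(C)O | intermediate (not isolated)
4 | (13E)‑labd‑13‑ene‑8α,15‑diol | OC/C=C(\C)CC[C@@H]1[C@@]2(C)CCCC(C)(C)[C@@H]2CC[C@@]1(C)O | intermediate (not isolated)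
5 | (13E)‑8α‑hydroxylabd‑13‑en‑15‑yl acetate, (2E)‑5‑[(1R,2R,4aS,8aS)‑2‑hydroxy‑2,5,5,8a‑tetramethyldecahydronaphthalen‑1‑yl]‑3‑methylpent‑2‑en‑1‑yl acetate | CC(=O)OC/C=C(\C)CC[C@@H]1[C@@]2(C)CCCC(C)(C)[C@@H]2CC[C@@]1(C)O | target

## Step count and risks
Total step count: 1. Longest linear sequence: 1.

The route has a single step, so the list of steps most likely to fail has one entry.

**Step 1 (the proposed new step)** has three ways to fail:
- **Slow transposition.** An allyl system with a primary terminus may shift too slowly at a temperature the lipase tolerates.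
- **Ionisation at C13.** Partial ionisation lets the C8 hydroxyl close to the manoyl oxides, which are a dead end.
- **Weak E/Z discrimination.** The lipase may not distinguish 4 from 3 well enough, giving an E/Z acetate mixture that needs AgNO3‑silica separation.

**Fallback (known chemistry, sets out from 1 and comes back at 4).**
Both tertiary hydroxyls of 1 are acetylated with AcCl and N,N‑dimethylaniline in CH2Cl2 to give sclareol 8,13‑diacetate F1.
PdCl2(MeCN)2 (5 mol%, divalent palladium) in THF at room temperature then moves the allylic acetate from C13 to C15. This is the cyclisation‑induced [3,3] rearrangement of allylic acetates, and it gives (13E)‑labd‑13‑ene‑8α,15‑diyl diacetate F2. Chromatography on AgNO3‑silica secures the E isomer.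
KOH in refluxing MeOH cleaves both esters to give isolated 4.
Finally 4 is acetylated only at its primary hydroxyl by the lipase half of step 1 (same enzyme, isopropenyl acetate, toluene) to reach 5.

## Further compounds
F1 | step 1 | sclareol 8,13‑diacetate, (13R)‑labd‑14‑ene‑8α,13‑diyl diacetate | C=C[C@](C)(OC(C)=O)CC[C@@H]1[C@@]2(C)CCCC(C)(C)[C@@H]2CC[C@@]1(C)OC(C)=O
F2 | step 1 | (13E)‑labd‑13‑ene‑8α,15‑diyl diacetate | CC(=O)OC/C=C(\C)CC[C@@H]1[C@@]2(C)CCCC(C)(C)[C@@H]2CC[C@@]1(C)OC(C)=O
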